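**Plan**

- Retrosynthetic cuts: (a) the five O–CH3 bonds and the quinone oxidation level, with a 1,2,4,5-tetramethoxynaphthalene masking the 2,5-dihydroxy-1,4-naphthoquinone; (b) the lactone C–O bond of the pyranone and the CH2–C(=O) bond to a dioxinone; (c) in one cut, the C-1'–C(=O) bond and the C-2'–O bond of the orcinol ring; (d) the ArCH2–CO2Me bond; (e) the C-4a–C-5 and C-8–C-8a bonds of the naphthalene (Diels–Alder).
- Enabling feature: the ketone carbon sits on C-1' of the orcinol ring, between C-2' (OH) and C-6' (CH3). An acyl group and an oxygen on adjacent ring carbons is what an aryne leaves on inserting into the C(acyl)–O bond of a carboxylic acid, and the CH3 beside the triple bond decides which aryne carbon takes the oxygen.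
- Forward order: the benzo ring C-5 to C-8 is built by cycloaddition onto 2,5-dibromobenzoquinone (OH, CO2Me and CH3 set by the diene); the quinone is masked; the side arm is extended by lateral carboxylation; the orcinol ring is joined as an aryne; the pyranone is closed from a dioxinone; global demethylation with air oxidation unmasks the target.
- Stereochemistry: the target has no stereocentre and no stereogenic double bond, so nothing has to be controlled.

Key step: step 9

Remark: the target is taken as the drawn 2-hydroxy-1,4-naphthoquinone / 4-hydroxy-2-pyranone tautomer; naphthoquinone atoms are C-1 to C-8a, orcinol ring atoms are primed.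

**Route**

Step 1
Reactants: 1 dimethyl isopropylidenemalonate
Product: 3 methyl 2-[methoxy(trimethylsilyloxy)methylidene]-3-methylbut-3-enoate, via lithium dienolate 2 (not isolated)
Conditions: LDA (1.1 equiv), THF, −78 °C; Me3SiCl, −78 °C → rt; filtered, used crude
Reagents that add atoms: chlorotrimethylsilane C[Si](C)(C)Cl
Why: γ-deprotonation of the alkylidene malonate and O-silylation of the dienolate (silyl ketene acetal formation) should give the 1,1-dioxygenated diene that carries C-5 to C-8 with the ester and the methyl group already in place.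

Step 2
Reactants: 3 methyl 2-[methoxy(trimethylsilyloxy)methylidene]-3-methylbut-3-enoate, 4 2,5-dibromo-1,4-benzoquinone
Product: 6 methyl 6-bromo-1-hydroxy-3-methyl-5,8-dioxo-5,8-dihydronaphthalene-2-carboxylate, via cycloadduct 5 (not isolated)
Conditions: toluene, −30 °C → rt (1.0 equiv of 3); then moist SiO2, CH2Cl2, rt
Reagents that add atoms: none
Why: Diels–Alder reaction of a vinylketene acetal with a haloquinone, then loss of HBr and of the acetal substituents (aromatization); the nucleophilic CH2 terminus of the diene should bond to the unbrominated quinone carbon, so the acetal carbon ends up on the C–Br carbon and the new OH is peri to the carbonyl remote from the remaining bromine.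

Step 3
Reactants: 6 methyl 6-bromo-1-hydroxy-3-methyl-5,8-dioxo-5,8-dihydronaphthalene-2-carboxylate
Product: 7 methyl 1-hydroxy-6-methoxy-3-methyl-5,8-dioxo-5,8-dihydronaphthalene-2-carboxylate
Conditions: NaOMe, MeOH, 0 °C → rt
Reagents that add atoms: sodium methoxide [Na+].[O-]C
Why: addition–elimination (ipso substitution) of the vinylogous acyl bromide of a 2-bromo-1,4-naphthoquinone by methoxide should fix the oxygen at C-2 of the future quinone.

Step 4
Reactants: 7 methyl 1-hydroxy-6-methoxy-3-methyl-5,8-dioxo-5,8-dihydronaphthalene-2-carboxylate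
Product: 9 methyl 1,5,6,8-tetramethoxy-3-methylnaphthalene-2-carboxylate, via hydroquinone 8 (not isolated)
Conditions: Na2S2O4, Bu4NBr (cat.), THF/H2O, rt; then KOH, Me2SO4, rt, under N2
Reagents that add atoms: dimethyl sulfate COS(=O)(=O)OC
Why: reductive methylation (dithionite reduction, then Williamson O-methylation of the three phenolic OH groups) should mask the quinone as an arene that tolerates the carbanion and aryne chemistry ahead.

Step 5
Reactants: 9 methyl 1,5,6,8-tetramethoxy-3-methylnaphthalene-2-carboxylate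
Product: 10 1,5,6,8-tetramethoxy-3-methylnaphthalene-2-carboxylic acid
Conditions: KOH, DMSO/H2O, 100 °C; then aq. HCl
Reagents that add atoms: potassium hydroxide [K+].[OH-]
Why: saponification of a doubly ortho-substituted aryl ester is slow, so poorly solvated hydroxide in hot DMSO is used, to which the aryl methyl ethers are inert.

Step 6
Reactants: 10 1,5,6,8-tetramethoxy-3-methylnaphthalene-2-carboxylic acid
Product: 12 1,5,6,8-tetramethoxy-3-(2-methoxy-2-oxoethyl)naphthalene-2-carboxylic acid, via dilithium dianion 11 (not isolated)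
Conditions: LDA (3.5 equiv), THF, −78 → 0 °C; (MeO)2CO, −78 °C → rt; then aq. HCl
Reagents that add atoms: dimethyl carbonate COC(=O)OC
Why: carboxylate-directed lateral lithiation of an o-toluic acid and C-acylation of the benzylic carbanion by dimethyl carbonate (homophthalic half-ester synthesis) should extend the arm, the excess base absorbing the more acidic arylacetate product.

Step 7
Reactants: 13 4-methoxy-2-methylphenol
Product: 14 2-bromo-4-methoxy-6-methylphenol
Conditions: NBS, MeCN, 0 °C
Reagents that add atoms: N-bromosuccinimide O=C1CCC(=O)N1Br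
Why: electrophilic aromatic bromination should go to the only free position ortho to the hydroxyl group, the para position being blocked by OMe.

Step 8
Reactants: 14 2-bromo-4-methoxy-6-methylphenol
Product: 17 4-methoxy-2-methyl-6-(trimethylsilyl)phenyl trifluoromethanesulfonate, via aryl trimethylsilyl ether 15 (not isolated), via lithium 2-silylphenoxide 16 (not isolated)
Conditions: HMDS, THF, 70 °C, then evaporation; n-BuLi, THF, −78 °C → rt; Tf2O, −78 °C → rt
Reagents that add atoms: hexamethyldisilazane C[Si](C)(C)N[Si](C)(C)C; trifluoromethanesulfonic anhydride O=S(=O)(OS(=O)(=O)C(F)(F)F)C(F)(F)F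
Why: O-silylation, bromine–lithium exchange with retro-Brook 1,3-O→C silyl shift and triflation of the phenoxide is the standard sequence to an o-silylaryl triflate aryne precursor.

Step 9
Reactants: 12 1,5,6,8-tetramethoxy-3-(2-methoxy-2-oxoethyl)naphthalene-2-carboxylic acid, 17 4-methoxy-2-methyl-6-(trimethylsilyl)phenyl trifluoromethanesulfonate
Product: 19 methyl 2-[3-(2-hydroxy-4-methoxy-6-methylbenzoyl)-4,5,7,8-tetramethoxynaphthalen-2-yl]acetate, via 5-methoxy-3-methylbenzyne 18 (not isolated)
Conditions: CsF (4 equiv), 17 (1.5 equiv), THF, 125 °C, sealed tube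
Reagents that add atoms: none
Why: Fluoride strips the silyl group of 17 and triflate leaves to give aryne 18; the cesium carboxylate of 12 adds through oxygen to the aryne carbon that has C–H as neighbour, the aryl anion formed next to the methyl group attacks the ester carbonyl (4-exo-trig) to a benzoxetene alkoxide, and this opens to the ketone and the phenoxide, a formal insertion of the aryne into the C(acyl)–O bond. The closest known reaction type is the fluoride-mediated insertion of arynes into the C–O bond of aromatic carboxylic acids to give o-hydroxyaryl ketones, an anionic Fries-type 1,3-O→C acyl shift. No ring of the product is closed (the four-membered ring is transient) and no stereocentre is formed. The step needs regioselectivity, oxygen to the aryne carbon distal to CH3: the methyl group beside the triple bond should block the proximal carbon against the doubly ortho-substituted naphthoate, while the methoxy group, meta and para to the two aryne carbons, should exert only a small inductive bias. It also needs the acyl shift to outrun protonation of the aryl anion, which the aprotic medium and the carbonyl held next to the anion should secure.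

Step 10
Reactants: 19 methyl 2-[3-(2-hydroxy-4-methoxy-6-methylbenzoyl)-4,5,7,8-tetramethoxynaphthalen-2-yl]acetate
Product: 20 2-[3-(2-hydroxy-4-methoxy-6-methylbenzoyl)-4,5,7,8-tetramethoxynaphthalen-2-yl]acetic acid
Conditions: LiOH, THF/H2O, rt; then aq. HCl
Reagents that add atoms: lithium hydroxide [Li+].[OH-]
Why: saponification of the unhindered arylacetate should be clean, the hindered diaryl ketone and the aryl ethers being inert to aqueous hydroxide.

Step 11
Reactants: 20 2-[3-(2-hydroxy-4-methoxy-6-methylbenzoyl)-4,5,7,8-tetramethoxynaphthalen-2-yl]acetic acid, 21 2,2,6-trimethyl-4H-1,3-dioxin-4-one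
Product: 24 6-{3-[3-(2-hydroxy-4-methoxy-6-methylbenzoyl)-4,5,7,8-tetramethoxynaphthalen-2-yl]-2-oxopropyl}-2,2-dimethyl-4H-1,3-dioxin-4-one, via lithium dienolate 22 (not isolated), via acyl imidazole 23 (not isolated)
Conditions: 21, LDA, THF, −78 °C (3.5 equiv of dienolate); 20, CDI (1.1 equiv), THF, rt, then added at −78 °C; aq. HCl
Reagents that add atoms: none
Why: γ-selective C-acylation of the dioxinone lithium dienolate by an acyl imidazole (crossed Claisen condensation) should give the keto-dioxinone, the excess dienolate deprotonating the chelated phenol and the product while the hindered diaryl ketone is not attacked at −78 °C.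

Step 12
Reactants: 24 6-{3-[3-(2-hydroxy-4-methoxy-6-methylbenzoyl)-4,5,7,8-tetramethoxynaphthalen-2-yl]-2-oxopropyl}-2,2-dimethyl-4H-1,3-dioxin-4-one
Product: 26 4-hydroxy-6-{[3-(2-hydroxy-4-methoxy-6-methylbenzoyl)-4,5,7,8-tetramethoxynaphthalen-2-yl]methyl}-2H-pyran-2-one, via acylketene 25 (not isolated)
Conditions: toluene, 110 °C
Reagents that add atoms: none
Why: retro-[4+2] loss of acetone from the dioxinone gives an acylketene that is trapped by the enol oxygen of the neighbouring ketone (6-ring lactonization) to the 4-hydroxy-2-pyranone under neutral conditions.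

Step 13
Reactants: 26 4-hydroxy-6-{[3-(2-hydroxy-4-methoxy-6-methylbenzoyl)-4,5,7,8-tetramethoxynaphthalen-2-yl]methyl}-2H-pyran-2-one
Product: 28 6-(2,4-dihydroxy-6-methylbenzoyl)-2,5-dihydroxy-7-[(4-hydroxy-2-oxo-2H-pyran-6-yl)methyl]naphthalene-1,4-dione, via hexahydroxy compound 27 (not isolated)
Conditions: BBr3 (excess), CH2Cl2, −78 °C → rt; then H2O, air, rt
Reagents that add atoms: none
Why: BBr3 ether cleavage should free all five aryl methyl ethers, and the liberated 1,2,4-trihydroxy ring (a hydroxyhydroquinone) should be autoxidized by air to the 2-hydroxy-1,4-quinone, the resorcinol-type ring and the pyranone being too electron-poor to be oxidized and the quinone oxygens already sitting where steps 2 and 3 placed them.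

**Compound list**

1 | dimethyl isopropylidenemalonate | COC(=O)C(=C(C)C)C(=O)OC | starting material
2 | lithium dienolate of 1 | [Li+].COC(=O)C(C(C)=C)=C([O-])OC | intermediate (not isolated)
3 | methyl 2-[methoxy(trimethylsilyloxy)methylidene]-3-methylbut-3-enoate | COC(=O)C(C(C)=C)=C(OC)O[Si](C)(C)C | intermediate
4 | 2,5-dibromo-1,4-benzoquinone | O=C1C=C(Br)C(=O)C=C1Br | starting material
5 | Diels–Alder cycloadduct, racemic, cis ring fusion (relative configuration shown), acetal carbon unassigned | COC(=O)C1=C(C)C[C@@H]2C(=O)C(Br)=CC(=O)[C@]2(Br)C1(OC)O[Si](C)(C)C | intermediate (not isolated)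
6 | methyl 6-bromo-1-hydroxy-3-methyl-5,8-dioxo-5,8-dihydronaphthalene-2-carboxylate | COC(=O)c1c(C)cc2C(=O)C(Br)=CC(=O)c2c1O | intermediate
7 | methyl 1-hydroxy-6-methoxy-3-methyl-5,8-dioxo-5,8-dihydronaphthalene-2-carboxylate | COC(=O)c1c(C)cc2C(=O)C(OC)=CC(=O)c2c1O | intermediate
8 | methyl 1,5,8-trihydroxy-6-methoxy-3-methylnaphthalene-2-carboxylate | COC(=O)c1c(C)cc2c(O)c(OC)cc(O)c2c1O | intermediate (not isolated)
9 | methyl 1,5,6,8-tetramethoxy-3-methylnaphthalene-2-carboxylate | COC(=O)c1c(C)cc2c(OC)c(OC)cc(OC)c2c1OC | intermediate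
10 | 1,5,6,8-tetramethoxy-3-methylnaphthalene-2-carboxylic acid | Cc1cc2c(OC)c(OC)cc(OC)c2c(OC)c1C(=O)O | intermediate
11 | dilithium dianion of 10 (carboxylate and benzylic carbanion) | [Li+].[Li+].[CH2-]c1cc2c(OC)c(OC)cc(OC)c2c(OC)c1C(=O)[O-] | intermediate (not isolated)
12 | 1,5,6,8-tetramethoxy-3-(2-methoxy-2-oxoethyl)naphthalene-2-carboxylic acid | COC(=O)Cc1cc2c(OC)c(OC)cc(OC)c2c(OC)c1C(=O)O | intermediate
13 | 4-methoxy-2-methylphenol | COc1ccc(O)c(C)c1 | starting material
14 | 2-bromo-4-methoxy-6-methylphenol | COc1cc(C)c(O)c(Br)c1 | intermediate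
15 | (2-bromo-4-methoxy-6-methylphenoxy)trimethylsilane | COc1cc(C)c(O[Si](C)(C)C)c(Br)c1 | intermediate (not isolated)
16 | lithium 4-methoxy-2-methyl-6-(trimethylsilyl)phenoxide | [Li+].COc1cc(C)c([O-])c([Si](C)(C)C)c1 | intermediate (not isolated)
17 | 4-methoxy-2-methyl-6-(trimethylsilyl)phenyl trifluoromethanesulfonate | COc1cc(C)c(OS(=O)(=O)C(F)(F)F)c([Si](C)(C)C)c1 | intermediate
18 | 5-methoxy-3-methylbenzyne (1,2-didehydro-5-methoxy-3-methylbenzene) | COC1=CC#CC(C)=C1 | intermediate (not isolated)
19 | methyl 2-[3-(2-hydroxy-4-methoxy-6-methylbenzoyl)-4,5,7,8-tetramethoxynaphthalen-2-yl]acetate | COC(=O)Cc1cc2c(OC)c(OC)cc(OC)c2c(OC)c1C(=O)c1c(C)cc(OC)cc1O | intermediate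
20 | 2-[3-(2-hydroxy-4-methoxy-6-methylbenzoyl)-4,5,7,8-tetramethoxynaphthalen-2-yl]acetic acid | OC(=O)Cc1cc2c(OC)c(OC)cc(OC)c2c(OC)c1C(=O)c1c(C)cc(OC)cc1O | intermediate
21 | 2,2,6-trimethyl-4H-1,3-dioxin-4-one | CC1=CC(=O)OC(C)(C)O1 | starting material
22 | lithium 2,2-dimethyl-6-methylidene-6H-1,3-dioxin-4-olate (dienolate of 21) | [Li+].[O-]C1=CC(=C)OC(C)(C)O1 | intermediate (not isolated)
23 | 1-{[3-(2-hydroxy-4-methoxy-6-methylbenzoyl)-4,5,7,8-tetramethoxynaphthalen-2-yl]acetyl}imidazole | O=C(Cc1cc2c(OC)c(OC)cc(OC)c2c(OC)c1C(=O)c1c(C)cc(OC)cc1O)n1ccnc1 | intermediate (not isolated)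
24 | 6-{3-[3-(2-hydroxy-4-methoxy-6-methylbenzoyl)-4,5,7,8-tetramethoxynaphthalen-2-yl]-2-oxopropyl}-2,2-dimethyl-4H-1,3-dioxin-4-one | CC1(C)OC(CC(=O)Cc2cc3c(OC)c(OC)cc(OC)c3c(OC)c2C(=O)c2c(C)cc(OC)cc2O)=CC(=O)O1 | intermediate
25 | acylketene, 6-aryl-3,5-dioxohex-1-en-1-one (aryl as in 24) | O=C=CC(=O)CC(=O)Cc1cc2c(OC)c(OC)cc(OC)c2c(OC)c1C(=O)c1c(C)cc(OC)cc1O | intermediate (not isolated)
26 | 4-hydroxy-6-{[3-(2-hydroxy-4-methoxy-6-methylbenzoyl)-4,5,7,8-tetramethoxynaphthalen-2-yl]methyl}-2H-pyran-2-one | COc1cc(C)c(C(=O)c2c(Cc3cc(O)cc(=O)o3)cc3c(OC)c(OC)cc(OC)c3c2OC)c(O)c1 | intermediate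
27 | 6-{[3-(2,4-dihydroxy-6-methylbenzoyl)-4,5,7,8-tetrahydroxynaphthalen-2-yl]methyl}-4-hydroxy-2H-pyran-2-one | Cc1cc(O)cc(O)c1C(=O)c1c(Cc2cc(O)cc(=O)o2)cc2c(O)c(O)cc(O)c2c1O | intermediate (not isolated)
28 | 6-(2,4-dihydroxy-6-methylbenzoyl)-2,5-dihydroxy-7-[(4-hydroxy-2-oxo-2H-pyran-6-yl)methyl]naphthalene-1,4-dione | Cc1cc(O)cc(O)c1C(=O)c1c(Cc2cc(O)cc(=O)o2)cc2c(c1O)C(=O)C=C(O)C2=O | target

**Count and risks**

Total step count: 13. Longest linear sequence: 11 steps (steps 1–6 and 9–13); steps 7 and 8 form the short branch.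

Steps most likely to fail:

1. Step 9. The carboxylate may add to the wrong aryne carbon, since the methyl group is only a modest steric director. The aryl anion may also be protonated (for instance by the arylacetate CH2) before the hindered 1,3-acyl shift, so that the reaction stops at O-arylation. The fallback sets out from 12 and comes back at 19. Oxalyl chloride with catalytic DMF in CH2Cl2 should give 1,5,6,8-tetramethoxy-3-(2-methoxy-2-oxoethyl)naphthalene-2-carbonyl chloride F1. This should acylate commercial 3-methoxy-5-methylphenol (Et3N, DMAP, CH2Cl2) to 3-methoxy-5-methylphenyl 1,5,6,8-tetramethoxy-3-(2-methoxy-2-oxoethyl)naphthalene-2-carboxylate F2. A Lewis acid Fries rearrangement (TiCl4, 1,2-dichloroethane, high dilution) should then move the acyl group to the ring carbon between the ester oxygen and CH3, para to OMe, the doubly ortho-substituted aroyl group ionizing easily to its acylium ion, and so give 19.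

2. Step 11. The basic dienolate may enolize the arylacetyl imidazole (ketene formation and return of acid 20), and the acyl group may be transferred to the phenol oxygen. The fallback sets out from 20 and comes back at 26, without passing through 24. Oxalyl chloride should give 2-[3-(2-hydroxy-4-methoxy-6-methylbenzoyl)-4,5,7,8-tetramethoxynaphthalen-2-yl]acetyl chloride F3. A Mukaiyama-type C-acylation of 1-methoxy-1,3-bis(trimethylsilyloxy)buta-1,3-diene (CH2Cl2, −78 °C → rt, no base) should give methyl 6-[3-(2-hydroxy-4-methoxy-6-methylbenzoyl)-4,5,7,8-tetramethoxynaphthalen-2-yl]-3,5-dioxohexanoate F4. Lactonization of the 3,5-dioxo ester (DBU, toluene, 60 °C) should close the pyranone 26.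

3. Step 13. Ether cleavage may be incomplete at the methoxy group para to the ketone, the hexahydroxy intermediate may be over-oxidized by air and the hydrogen peroxide it forms, and the Lewis acid may promote condensation of the pyranone with the ketone. The fallback sets out from 26 and comes back at 28. Oxidative demethylation with ceric ammonium nitrate (MeCN/H2O, 0 °C) should convert the para-dimethoxy ring first, giving 6-(2-hydroxy-4-methoxy-6-methylbenzoyl)-2,5-dimethoxy-7-[(4-hydroxy-2-oxo-2H-pyran-6-yl)methyl]naphthalene-1,4-dione F5, so that no air-sensitive polyphenol is handled. BBr3 (CH2Cl2, −78 °C → rt) should then cleave the remaining three methyl ethers (peri, vinylogous ester, and para to the ketone) to 28.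

**Further compounds**

F1 | step 9 | 1,5,6,8-tetramethoxy-3-(2-methoxy-2-oxoethyl)naphthalene-2-carbonyl chloride | COC(=O)Cc1cc2c(OC)c(OC)cc(OC)c2c(OC)c1C(Cl)=O
F2 | step 9 | 3-methoxy-5-methylphenyl 1,5,6,8-tetramethoxy-3-(2-methoxy-2-oxoethyl)naphthalene-2-carboxylate | COC(=O)Cc1cc2c(OC)c(OC)cc(OC)c2c(OC)c1C(=O)Oc1cc(C)cc(OC)c1
F3 | step 11 | 2-[3-(2-hydroxy-4-methoxy-6-methylbenzoyl)-4,5,7,8-tetramethoxynaphthalen-2-yl]acetyl chloride | ClC(=O)Cc1cc2c(OC)c(OC)cc(OC)c2c(OC)c1C(=O)c1c(C)cc(OC)cc1O
F4 | step 11 | methyl 6-[3-(2-hydroxy-4-methoxy-6-methylbenzoyl)-4,5,7,8-tetramethoxynaphthalen-2-yl]-3,5-dioxohexanoate | COC(=O)CC(=O)CC(=O)Cc1cc2c(OC)c(OC)cc(OC)c2c(OC)c1C(=O)c1c(C)cc(OC)cc1O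
F5 | step 13 | 6-(2-hydroxy-4-methoxy-6-methylbenzoyl)-2,5-dimethoxy-7-[(4-hydroxy-2-oxo-2H-pyran-6-yl)methyl]naphthalene-1,4-dione | COc1cc(C)c(C(=O)c2c(Cc3cc(O)cc(=O)o3)cc3c(c2OC)C(=O)C=C(OC)C3=O)c(O)c1
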